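## Retrosynthetic overview

- **Feature.** Ring F is a pyrogallol with OH on C-3, C-4 and C-5 and H on C-2 and C-6. Its C-1 oxygen is bound to C-4 of ring E, a carbon flanked by the oxygens on E C-3 and E C-5. O-arylation of the ring E phenol serves this ether worst.
- **Key disconnection.** Ring F is cut into the ethynyl ether of the ring E phenol (F C-1, C-2) and a dimethoxyvinylketene (F C-3 to C-6) released from a diazoketone. The E–O–F bond therefore exists before ring F does.
- **Other four ethers.** They are cut at their crowded carbons (D C-4, C C-2, B C-4, A C-1). Each ring enters as a formyl-activated aryl bromide and is joined to the C-1 phenol at the end of the growing chain. Baeyer–Villiger oxidation then turns its formyl group into the next phenol.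
- **Order.** Ring E is bought (syringaldehyde) and ring F is the only ring formed. Rings D, C, B and A are then attached one at a time, and cleavage of all methyl ethers ends the route.

Key step: step 8

Remark: the target has no stereocentre. Rings are lettered A to F from the 2,4,6-trihydroxyphenoxy end to the 3,4,5-trihydroxyphenoxy end. A C-1 carries the oxygen to B C-1, B C-4 the oxygen to C C-1, C C-2 the oxygen to D C-1, D C-4 the oxygen to E C-1, and E C-4 the oxygen to F C-1.

## Route

Step 1
Reactants: 1 syringaldehyde (4-hydroxy-3,5-dimethoxybenzaldehyde)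
Product: 3 2,6-dimethoxybenzene-1,4-diol, via aryl formate 2 (not isolated)
Conditions: 30% aq H2O2 (1.05 equiv), NaOH, H2O/THF, 0 °C to rt, N2; then 1 M HCl
Reagents that add atoms: hydrogen peroxide, OO
Why: Dakin oxidation, in which the para hydroxyl group drives aryl migration in the peroxide adduct and the formate is hydrolysed in the same basic medium.

Step 2
Reactants: 3 2,6-dimethoxybenzene-1,4-diol
Product: 4 4-(benzyloxy)-2,6-dimethoxyphenol
Conditions: BnBr (1.0 equiv), K2CO3 (1.0 equiv), acetone, rt, N2
Reagents that add atoms: benzyl bromide, BrCc1ccccc1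
Why: Williamson etherification with one equivalent of halide, in which the unflanked and more acidic C-4 hydroxyl (meta to both methoxy groups) should react ahead of the C-1 hydroxyl, which is screened and hydrogen-bonded by its two ortho methoxy groups.

Step 3
Reactants: 4 4-(benzyloxy)-2,6-dimethoxyphenol; 5 trichloroethylene
Product: 6 5-(benzyloxy)-2-[(E)-1,2-dichloroethenoxy]-1,3-dimethoxybenzene
Conditions: 5 (1.5 equiv), K2CO3, DMF, 70 °C
Reagents that add atoms: none
Why: Base-induced loss of HCl from 5 gives dichloroacetylene, a slim linear electrophile to which even the doubly flanked phenoxide adds in anti fashion, the standard elimination–addition route to (E)-1,2-dichlorovinyl aryl ethers.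

Step 4
Reactants: 6 5-(benzyloxy)-2-[(E)-1,2-dichloroethenoxy]-1,3-dimethoxybenzene
Product: 9 5-(benzyloxy)-2-(ethynyloxy)-1,3-dimethoxybenzene, via chloroethynyl ether 7 (not isolated), via lithium acetylide 8 (not isolated)
Conditions: n-BuLi (2.5 equiv), THF, −78 to −40 °C; then H2O, −78 °C; kept cold and used at once
Reagents that add atoms: none
Why: β-Elimination of HCl by the first equivalent of n-BuLi and chlorine–lithium exchange by the second give the aryloxyacetylide, which water protonates, and at −78 °C neither benzylic deprotonation nor ring lithiation should compete with this standard dichlorovinyl ether to ynol ether conversion.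

Step 5
Reactants: 10 methyl methoxyacetate; 11 methyl formate
Product: 13 methyl (Z)-2,3-dimethoxyprop-2-enoate, via sodium enolate 12 (not isolated)
Conditions: NaH, 11 (excess), THF, 0 °C to rt; then Me2SO4, DMF, rt
Reagents that add atoms: dimethyl sulfate, COS(=O)(=O)OC
Why: Crossed Claisen condensation (formylation) at the only enolisable carbon, then O-methylation of the enolate by the hard electrophile as is usual for β-methoxyacrylates, favouring the isomer with the β-methoxy group trans to the ester (Z).

Step 6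
Reactants: 13 methyl (Z)-2,3-dimethoxyprop-2-enoate
Product: 14 (Z)-2,3-dimethoxyprop-2-enoic acid
Conditions: LiOH, THF/H2O, 0 °C to rt; then 1 M HCl to pH 3, 0 °C
Reagents that add atoms: lithium hydroxide, [Li+].[OH-]
Why: Ester saponification by acyl–oxygen cleavage, which the donor-substituted C=C, a poor Michael acceptor, should survive together with the brief cold acidification.

Step 7
Reactants: 14 (Z)-2,3-dimethoxyprop-2-enoic acid
Product: 16 (Z)-1-diazo-3,4-dimethoxybut-3-en-2-one, via mixed anhydride 15 (not isolated)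
Conditions: i-BuOCOCl, N-methylmorpholine, THF, −15 °C; then CH2N2 (excess, Et2O, made beforehand from N-methyl-N-nitroso-p-toluenesulfonamide/KOH), 0 °C to rt
Reagents that add atoms: diazomethane, C=[N+]=[N-]; isobutyl chloroformate, CC(C)COC(=O)Cl (its atoms stay only in 15)
Why: Acylation of diazomethane by a mixed carbonic anhydride (first stage of the Arndt–Eistert sequence), in which the two methoxy donors make the C=C too electron-rich for the dipolar cycloaddition of diazomethane that troubles ordinary enoyl derivatives.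

Step 8
Reactants: 9 5-(benzyloxy)-2-(ethynyloxy)-1,3-dimethoxybenzene; 16 (Z)-1-diazo-3,4-dimethoxybut-3-en-2-one
Product: 21 5-[4-(benzyloxy)-2,6-dimethoxyphenoxy]-2,3-dimethoxyphenol, via vinylketene 17 (not isolated), via vinylcyclobutenone 18 (not isolated), via dienylketene 19 (not isolated), via cyclohexadienone 20 (not isolated)
Conditions: 9 (1.2 equiv), slow addition of 16, degassed ClCH2CH2Cl, hν (300 nm, Pyrex), 25 °C; then 80 °C, 3 h
Reagents that add atoms: none
Why: Light expels N2 from 16 and the dimethoxyvinyl group shifts from the carbonyl carbon (later F C-3) to the diazo carbon (later F C-6), a Wolff rearrangement that makes F C-5–C-6 and releases vinylketene 17. The nucleophilic terminal carbon of 9 attacks the ketene carbonyl carbon, so the [2+2] cycloaddition forms F C-2–C-3 and F C-1–C-6 and gives cyclobutenone 18, which on warming opens in a 4π electrocyclic step (C-3–C-6 breaks) to dienylketene 19. Ring F, the only ring closed, forms by thermal 6π electrocyclisation of 19, which joins the ketene carbon C-3 to the methoxy-bearing terminus C-4, and dienone 20 tautomerises to phenol 21. This is the Danheiser benzannulation in its diazoketone form, in which ynol ethers and other heteroatom-substituted alkynes are the usual ketenophiles. No stereocentre is left, since the sp3 carbons of 18 and 20 become aromatic and the enol ether geometry, even if light scrambles it, is erased. The selectivity needed is the orientation of the [2+2] step, and the polarity of the ynol ether (electron-rich CH terminus) secures it, placing the ring E oxygen meta to the new hydroxyl and para to the C-4 methoxy group, while light above 290 nm spares the benzyl aryl ether and any 17 that closes to its own cyclobutenone re-opens at 80 °C.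

Step 9
Reactants: 21 5-[4-(benzyloxy)-2,6-dimethoxyphenoxy]-2,3-dimethoxyphenol
Product: 22 5-(benzyloxy)-1,3-dimethoxy-2-(3,4,5-trimethoxyphenoxy)benzene
Conditions: MeI, K2CO3, acetone, 50 °C
Reagents that add atoms: iodomethane, CI
Why: Williamson methylation of the only free phenol caps F C-3 so that it cannot act as a nucleophile in the later couplings.

Step 10
Reactants: 22 5-(benzyloxy)-1,3-dimethoxy-2-(3,4,5-trimethoxyphenoxy)benzene
Product: 23 3,5-dimethoxy-4-(3,4,5-trimethoxyphenoxy)phenol (E–F phenol)
Conditions: H2 (1 atm), 10% Pd/C, EtOAc/MeOH, rt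
Reagents that add atoms: none
Why: Catalytic hydrogenolysis cleaves only the benzylic C–O bond, aryl methyl and diaryl ethers being inert.

Step 11
Reactants: 23 E–F phenol; 24 4-bromo-3,5-dimethoxybenzaldehyde
Product: 25 trimer aldehyde D–E–F 4-[3,5-dimethoxy-4-(3,4,5-trimethoxyphenoxy)phenoxy]-3,5-dimethoxybenzaldehyde
Conditions: CuI (10 mol %), picolinic acid (20 mol %), K3PO4 (2 equiv), DMSO, 95 °C, Ar
Reagents that add atoms: none
Why: Ullmann-type copper-catalysed C–O coupling with a ligand system suited to ortho-substituted partners, in which the nucleophile is an unflanked phenoxide and the crowded carbon D C-4 is the electrophile, its C–Br bond activated by the para formyl group.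

Step 12
Reactants: 25 trimer aldehyde D–E–F
Product: 27 trimer phenol D–E–F 4-[3,5-dimethoxy-4-(3,4,5-trimethoxyphenoxy)phenoxy]-3,5-dimethoxyphenol, via trimer formate 26 (not isolated)
Conditions: mCPBA, CH2Cl2, 0 °C to rt; then K2CO3 (cat.), MeOH, rt
Reagents that add atoms: 3-chloroperoxybenzoic acid, OOC(=O)c1cccc(Cl)c1
Why: Baeyer–Villiger oxidation in which the electron-rich aryl group (para aryloxy donor) migrates in preference to hydride, as it does in 3,4,5-trimethoxybenzaldehyde, and transesterification then frees the phenol.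

Step 13
Reactants: 27 trimer phenol D–E–F; 28 2-bromo-3,4,5-trimethoxybenzaldehyde
Product: 29 tetramer aldehyde C–D–E–F (3,4,5-trimethoxybenzaldehyde bearing at C-2 the aryloxy group of 27)
Conditions: CuI (20 mol %), picolinic acid (40 mol %), K3PO4 (2 equiv), DMSO, 100 °C, Ar
Reagents that add atoms: none
Why: Ullmann-type coupling of an unflanked phenoxide with an ortho-formyl bromide, the carbonyl oxygen assisting copper at the C–Br bond as in the classical couplings of 2-bromo-3,4,5-trimethoxybenzoyl compounds.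

Step 14
Reactants: 29 tetramer aldehyde C–D–E–F
Product: 31 tetramer phenol C–D–E–F (3,4,5-trimethoxyphenol bearing at C-2 the aryloxy group of 27), via tetramer formate 30 (not isolated)
Conditions: mCPBA, CH2Cl2, 0 °C to rt; then K2CO3 (cat.), MeOH, rt
Reagents that add atoms: 3-chloroperoxybenzoic acid, OOC(=O)c1cccc(Cl)c1
Why: Baeyer–Villiger oxidation made easy by the ortho aryloxy and para methoxy donors on the migrating ring C, followed by methanolysis of the formate to the C C-1 phenol.

Step 15
Reactants: 31 tetramer phenol C–D–E–F; 24 4-bromo-3,5-dimethoxybenzaldehyde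
Product: 32 pentamer aldehyde B–C–D–E–F (3,5-dimethoxybenzaldehyde bearing at C-4 the aryloxy group of 31)
Conditions: CuI (20 mol %), picolinic acid (40 mol %), K3PO4 (2 equiv), DMSO, 105 °C, Ar
Reagents that add atoms: none
Why: The same Ullmann-type coupling, here giving a diaryl ether with three ortho substituents, a pattern within the reach of the picolinic acid system and helped by the para formyl group on the bromide.

Step 16
Reactants: 32 pentamer aldehyde B–C–D–E–F
Product: 34 pentamer phenol B–C–D–E–F (3,5-dimethoxyphenol bearing at C-4 the aryloxy group of 31), via pentamer formate 33 (not isolated)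
Conditions: mCPBA, CH2Cl2, 0 °C to rt; then K2CO3 (cat.), MeOH, rt
Reagents that add atoms: 3-chloroperoxybenzoic acid, OOC(=O)c1cccc(Cl)c1
Why: Baeyer–Villiger oxidation and formate methanolysis exactly as in step 12, the formyl group being the only function that reacts with the peracid at this temperature.

Step 17
Reactants: 34 pentamer phenol B–C–D–E–F; 24 4-bromo-3,5-dimethoxybenzaldehyde
Product: 35 hexamer aldehyde A–B–C–D–E–F (3,5-dimethoxybenzaldehyde bearing at C-4 the aryloxy group of 34)
Conditions: CuI (10 mol %), picolinic acid (20 mol %), K3PO4 (2 equiv), DMSO, 95 °C, Ar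
Reagents that add atoms: none
Why: Ullmann-type coupling of the unflanked B C-1 phenoxide with the formyl-activated bromide, the same pairing as in step 11.

Step 18
Reactants: 35 hexamer aldehyde A–B–C–D–E–F
Product: 37 hexamer phenol (tetradeca-O-methyl ether of the target; free OH on A C-4), via hexamer formate 36 (not isolated)
Conditions: mCPBA, CH2Cl2, 0 °C to rt; then K2CO3 (cat.), MeOH, rt
Reagents that add atoms: 3-chloroperoxybenzoic acid, OOC(=O)c1cccc(Cl)c1
Why: Baeyer–Villiger oxidation and methanolysis as in step 12 put the last oxygen on A C-4, which needs no capping because it is a free hydroxyl in the target.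

Step 19
Reactants: 37 hexamer phenol
Product: 38 target CNP0270681.0
Conditions: BBr3 (1 M in CH2Cl2, about 3 equiv per OMe), CH2Cl2, −78 °C to rt, Ar; then H2O, 0 °C; Sephadex LH-20, degassed MeOH
Reagents that add atoms: none
Why: Lewis acid-mediated cleavage of the fourteen aryl methyl ethers by bromide attack on the boron-activated methyl groups, a reaction that leaves diaryl ether bonds untouched.

## Compound list

1 | syringaldehyde (4-hydroxy-3,5-dimethoxybenzaldehyde) | COc1cc(C=O)cc(OC)c1O | starting material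
2 | 4-hydroxy-3,5-dimethoxyphenyl formate | O=COc1cc(OC)c(O)c(OC)c1 | intermediate
3 | 2,6-dimethoxybenzene-1,4-diol | COc1cc(O)cc(OC)c1O | intermediate
4 | 4-(benzyloxy)-2,6-dimethoxyphenol | COc1cc(OCc2ccccc2)cc(OC)c1O | intermediate
5 | trichloroethylene | ClC=C(Cl)Cl | starting material
6 | 5-(benzyloxy)-2-[(E)-1,2-dichloroethenoxy]-1,3-dimethoxybenzene | Cl/C=C(/Cl)Oc1c(OC)cc(OCc2ccccc2)cc1OC | intermediate
7 | 5-(benzyloxy)-2-(chloroethynyloxy)-1,3-dimethoxybenzene | ClC#COc1c(OC)cc(OCc2ccccc2)cc1OC | intermediate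
8 | lithium [4-(benzyloxy)-2,6-dimethoxyphenoxy]acetylide | [Li]C#COc1c(OC)cc(OCc2ccccc2)cc1OC | intermediate
9 | 5-(benzyloxy)-2-(ethynyloxy)-1,3-dimethoxybenzene (ring E ynol ether) | C#COc1c(OC)cc(OCc2ccccc2)cc1OC | intermediate
10 | methyl methoxyacetate | COCC(=O)OC | starting material
11 | methyl formate | COC=O | starting material
12 | sodium 2,3-dimethoxy-3-oxoprop-1-en-1-olate (geometry not defined) | [Na+].[O-]C=C(OC)C(=O)OC | intermediate
13 | methyl (Z)-2,3-dimethoxyprop-2-enoate | COC(=O)/C(OC)=C/OC | intermediate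
14 | (Z)-2,3-dimethoxyprop-2-enoic acid | OC(=O)/C(OC)=C/OC | intermediate
15 | (Z)-2,3-dimethoxyprop-2-enoic isobutyl carbonic anhydride | CC(C)COC(=O)OC(=O)/C(OC)=C/OC | intermediate
16 | (Z)-1-diazo-3,4-dimethoxybut-3-en-2-one | [N-]=[N+]=CC(=O)/C(OC)=C/OC | intermediate
17 | (Z)-3,4-dimethoxybuta-1,3-dien-1-one (vinylketene) | O=C=C/C(OC)=C/OC | intermediate
18 | 3-[4-(benzyloxy)-2,6-dimethoxyphenoxy]-4-[(Z)-1,2-dimethoxyethenyl]cyclobut-2-en-1-one (racemic) | O=C1C=C(Oc2c(OC)cc(OCc3ccccc3)cc2OC)C1/C(OC)=C/OC | intermediate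
19 | (3E,5Z)-3-[4-(benzyloxy)-2,6-dimethoxyphenoxy]-5,6-dimethoxyhexa-1,3,5-trien-1-one (dienylketene) | O=C=C/C(Oc1c(OC)cc(OCc2ccccc2)cc1OC)=C\C(OC)=C\OC | intermediate
20 | 3-[4-(benzyloxy)-2,6-dimethoxyphenoxy]-5,6-dimethoxycyclohexa-2,4-dien-1-one (racemic) | O=C1C=C(Oc2c(OC)cc(OCc3ccccc3)cc2OC)C=C(OC)C1OC | intermediate
21 | 5-[4-(benzyloxy)-2,6-dimethoxyphenoxy]-2,3-dimethoxyphenol | Oc1cc(Oc2c(OC)cc(OCc3ccccc3)cc2OC)cc(OC)c1OC | intermediate
22 | 5-(benzyloxy)-1,3-dimethoxy-2-(3,4,5-trimethoxyphenoxy)benzene | COc1cc(Oc2c(OC)cc(OCc3ccccc3)cc2OC)cc(OC)c1OC | intermediate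
23 | 3,5-dimethoxy-4-(3,4,5-trimethoxyphenoxy)phenol (E–F phenol) | Oc1cc(OC)c(Oc2cc(OC)c(OC)c(OC)c2)c(OC)c1 | intermediate
24 | 4-bromo-3,5-dimethoxybenzaldehyde | O=Cc1cc(OC)c(Br)c(OC)c1 | starting material
25 | trimer aldehyde D–E–F | O=Cc1cc(OC)c(Oc2cc(OC)c(Oc3cc(OC)c(OC)c(OC)c3)c(OC)c2)c(OC)c1 | intermediate
26 | trimer formate D–E–F | O=COc1cc(OC)c(Oc2cc(OC)c(Oc3cc(OC)c(OC)c(OC)c3)c(OC)c2)c(OC)c1 | intermediate
27 | trimer phenol D–E–F | Oc1cc(OC)c(Oc2cc(OC)c(Oc3cc(OC)c(OC)c(OC)c3)c(OC)c2)c(OC)c1 | intermediate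
28 | 2-bromo-3,4,5-trimethoxybenzaldehyde | O=Cc1cc(OC)c(OC)c(OC)c1Br | starting material
29 | tetramer aldehyde C–D–E–F | O=Cc1cc(OC)c(OC)c(OC)c1Oc1cc(OC)c(Oc2cc(OC)c(Oc3cc(OC)c(OC)c(OC)c3)c(OC)c2)c(OC)c1 | intermediate
30 | tetramer formate C–D–E–F | O=COc1cc(OC)c(OC)c(OC)c1Oc1cc(OC)c(Oc2cc(OC)c(Oc3cc(OC)c(OC)c(OC)c3)c(OC)c2)c(OC)c1 | intermediate
31 | tetramer phenol C–D–E–F | Oc1cc(OC)c(OC)c(OC)c1Oc1cc(OC)c(Oc2cc(OC)c(Oc3cc(OC)c(OC)c(OC)c3)c(OC)c2)c(OC)c1 | intermediate
32 | pentamer aldehyde B–C–D–E–F | O=Cc1cc(OC)c(Oc2cc(OC)c(OC)c(OC)c2Oc2cc(OC)c(Oc3cc(OC)c(Oc4cc(OC)c(OC)c(OC)c4)c(OC)c3)c(OC)c2)c(OC)c1 | intermediate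
33 | pentamer formate B–C–D–E–F | O=COc1cc(OC)c(Oc2cc(OC)c(OC)c(OC)c2Oc2cc(OC)c(Oc3cc(OC)c(Oc4cc(OC)c(OC)c(OC)c4)c(OC)c3)c(OC)c2)c(OC)c1 | intermediate
34 | pentamer phenol B–C–D–E–F | Oc1cc(OC)c(Oc2cc(OC)c(OC)c(OC)c2Oc2cc(OC)c(Oc3cc(OC)c(Oc4cc(OC)c(OC)c(OC)c4)c(OC)c3)c(OC)c2)c(OC)c1 | intermediate
35 | hexamer aldehyde A–B–C–D–E–F | O=Cc1cc(OC)c(Oc2cc(OC)c(Oc3cc(OC)c(OC)c(OC)c3Oc3cc(OC)c(Oc4cc(OC)c(Oc5cc(OC)c(OC)c(OC)c5)c(OC)c4)c(OC)c3)c(OC)c2)c(OC)c1 | intermediate
36 | hexamer formate A–B–C–D–E–F | O=COc1cc(OC)c(Oc2cc(OC)c(Oc3cc(OC)c(OC)c(OC)c3Oc3cc(OC)c(Oc4cc(OC)c(Oc5cc(OC)c(OC)c(OC)c5)c(OC)c4)c(OC)c3)c(OC)c2)c(OC)c1 | intermediate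
37 | hexamer phenol (tetradeca-O-methyl ether of the target, free OH on A C-4) | Oc1cc(OC)c(Oc2cc(OC)c(Oc3cc(OC)c(OC)c(OC)c3Oc3cc(OC)c(Oc4cc(OC)c(Oc5cc(OC)c(OC)c(OC)c5)c(OC)c4)c(OC)c3)c(OC)c2)c(OC)c1 | intermediate
38 | CNP0270681.0 | Oc1cc(O)c(Oc2cc(O)c(Oc3cc(O)c(O)c(O)c3Oc3cc(O)c(Oc4cc(O)c(Oc5cc(O)c(O)c(O)c5)c(O)c4)c(O)c3)c(O)c2)c(O)c1 | target

## Step count

Total step count: 19.
Longest linear sequence: 16 steps (steps 1–4 and 8–19, from syringaldehyde).

## Steps most likely to fail

**Step 8.** The vinylketene may be used up by dimerisation, or by acylation of phenol already formed, faster than the only moderately nucleophilic aryl ynol ether traps it. The terminal ynol ether may also polymerise during irradiation or heating.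

The fallback sets out from bromide 24 and comes back at phenol 23. Ring F is bought instead of built, and the crowded carbon E C-4 acts as the electrophile. Commercial 3,4,5-trimethoxyphenol is coupled with 24 under the conditions of step 11 to give 3,5-dimethoxy-4-(3,4,5-trimethoxyphenoxy)benzaldehyde F1. mCPBA in CH2Cl2 converts this into 3,5-dimethoxy-4-(3,4,5-trimethoxyphenoxy)phenyl formate F2. Methanolysis of F2 (K2CO3 cat., MeOH) gives 23.

**Step 15.** Ligand exchange and carbon–bromine activation at a copper centre crowded by the ortho-aryloxy phenoxide and the doubly ortho-substituted bromide may be too slow. Protodebromination of the bromide and oxidative loss of the phenol would then take over.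

The fallback sets out from 24 and 31 and comes back at 32. It replaces metal catalysis by uncatalysed addition–elimination on a purpose-made fluoride.
- 24 is protected (ethane-1,2-diol, p-TsOH, toluene, water removal) as 2-(4-bromo-3,5-dimethoxyphenyl)-1,3-dioxolane F3.
- Bromine–lithium exchange (n-BuLi, THF, −78 °C) gives [4-(1,3-dioxolan-2-yl)-2,6-dimethoxyphenyl]lithium F4.
- N-fluorobenzenesulfonimide fluorinates this to 2-(4-fluoro-3,5-dimethoxyphenyl)-1,3-dioxolane F5.
- Dilute HCl frees 4-fluoro-3,5-dimethoxybenzaldehyde F6.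
- Phenol 31 and F6 (Cs2CO3, DMSO, 110 °C) then combine by SNAr. The para formyl group stabilises the anionic adduct, and the attack, perpendicular to the ring, is less sensitive to ortho bulk. The product is 32.

**Step 19.** Partly demethylated borate complexes may precipitate and stop the cleavage short of completion. The pyrogallol rings may also oxidise in air during isolation of the free polyphenol.

The fallback sets out from 37 and comes back at 38.
- 37 is demethylated in a homogeneous hard acid–soft nucleophile medium (AlCl3 in ethanethiol, 0 °C to rt).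
- The crude polyphenol is acetylated at once (Ac2O, pyridine) to the pentadecaacetate of the target F7, which can be chromatographed on silica and freed of under-cleaved material.
- Methanolic HCl under argon then removes the acetyl groups without passing through air-sensitive phenoxides and gives 38.

## Further compounds

F1 | step 8 | 3,5-dimethoxy-4-(3,4,5-trimethoxyphenoxy)benzaldehyde | O=Cc1cc(OC)c(Oc2cc(OC)c(OC)c(OC)c2)c(OC)c1
F2 | step 8 | 3,5-dimethoxy-4-(3,4,5-trimethoxyphenoxy)phenyl formate | O=COc1cc(OC)c(Oc2cc(OC)c(OC)c(OC)c2)c(OC)c1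
F3 | step 15 | 2-(4-bromo-3,5-dimethoxyphenyl)-1,3-dioxolane | COc1cc(C2OCCO2)cc(OC)c1Br
F4 | step 15 | [4-(1,3-dioxolan-2-yl)-2,6-dimethoxyphenyl]lithium | [Li]c1c(OC)cc(C2OCCO2)cc1OC
F5 | step 15 | 2-(4-fluoro-3,5-dimethoxyphenyl)-1,3-dioxolane | COc1cc(C2OCCO2)cc(OC)c1F
F6 | step 15 | 4-fluoro-3,5-dimethoxybenzaldehyde | O=Cc1cc(OC)c(F)c(OC)c1
F7 | step 19 | pentadecaacetate of the target | CC(=O)Oc1cc(OC(C)=O)c(Oc2cc(OC(C)=O)c(Oc3cc(OC(C)=O)c(OC(C)=O)c(OC(C)=O)c3Oc3cc(OC(C)=O)c(Oc4cc(OC(C)=O)c(Oc5cc(OC(C)=O)c(OC(C)=O)c(OC(C)=O)c5)c(OC(C)=O)c4)c(OC(C)=O)c3)c(OC(C)=O)c2)c(OC(C)=O)c1
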